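## The problem

The target 19 is a 1,2-dihydronaphthalene. C1 is a methine bearing the 4-hydroxyphenyl group, C2 a methine bearing a 2,4-dihydroxybenzoyl group, C3 an alkene carbon bearing the second 2,4-dihydroxybenzoyl group and C4 an alkene CH. Ring B (C1–C4, C4a, C8a) is fused through C4a–C8a to ring A, a catechol with hydroxyls at C6 and C7 and hydrogens at C5 and C8. The difficulty lies in the four contiguous substituted carbons of ring B, two of them adjacent sp3 centres. C1 (R) is doubly benzylic, has no acidifying neighbour and must be set absolutely. C2 (S) is α to a ketone and allylic, hence epimerisable; the trans isomer holds the C1 aryl and C2 aroyl groups pseudoaxial, clear of the peri hydrogen at C8 and of the C3 aroyl group, so C1 can dictate C2 by equilibration once ring B exists. The molecule tolerates little: seven phenols (one catechol) that oxidise in base and air, a 2-ene-1,4-dione that acid can cyclodehydrate to a furan, ortho-hydroxyaryl ketones that can add to C4 in flavanone fashion, and a dihydroarene one dehydrogenation away from a naphthalene. The phenols therefore stay masked to the end, and strong base, oxidants and hot acid are kept from the late intermediates. The enabling feature is ring A itself: oxygen on adjacent C6 and C7, hydrogen on C5 and C8, fusion at C4a–C8a. This is the pattern left when a 3-alkoxyfuran (C8a, C8, C7 with its alkoxy group, C6 and the ring oxygen) adds across an alkyne (C4a, C5) and the oxygen bridge opens toward C6.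

## Retrosynthesis

**19 ⇒ 18 (six O–CH3 bonds).** The last operation is global O-demethylation of hexamethyl ether 18. The C7 oxygen is born as a methyl ether from the furan, so one methyl cleavage is unavoidable; using methyl on the other five oxygens keeps the unmasking to one step. Methyl ethers survive hydroxide, lithium amides, aqueous rhodium catalysis and heat. The forward reaction must cleave six ethers without cyclodehydrating the 1,4-diketone.

**18 ⇒ 15 (C4a–C8a and C5–C6, oxygen bridge C8a–O–C6 restored).** Retro-aromatisation of ring A to oxanorbornadiene 16 and retro-[4+2] give furyl enyne diketone 15. Cutting C4–C4a or C1–C8a instead would need a purchased, differentiated arene for ring A and, for C1–C8a, a cation at C1 that erases the only stereocentre that cannot be repaired. The chosen cut removes both rings at once, leaving an acyclic chain that carries C1 and C2, a 4-methoxyfuran and a terminal alkyne. The forward reaction needs the alkyne cis to C2 on C3=C4 and an acid-free history. C2 may be an epimer mixture, because the cis product 17 is equilibrated to 18 in the same flask.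

**15 ⇒ 14 ⇒ 12 ⇒ 10 + 11 (C3=C4).** The enyne comes from 1,4-diketone 10 and 3-(trimethylsilyl)propynal 11 by aldol addition (12), elimination (14) and desilylation (15). The aldehyde supplies C4, C4a and C5 in one piece. A Sonogashira coupling on an enol triflate is one step longer and is kept in reserve. The forward reaction needs enolisation at the C3 methylene, not the C2 methine. Only C3 carries the two hydrogens needed to form an alkylidene, and the E geometry is the normal outcome for an α-branched enone.

**10 ⇒ 8 + 9 (C2–C3).** The 1,4-dicarbonyl relationship is dissonant, so one partner is umpoled: the enolate of ketone 8 is alkylated with phenacyl bromide 9. Both aroyl groups are the same 2,4-dimethoxybenzoyl unit, so no differentiation is needed. No useful control of C2 is asked of this step.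

**8 ⇒ 6 + 7 (C1–aryl).** The diarylmethine C1 is β to the ketone and is set by rhodium-catalysed asymmetric 1,4-addition of boronic acid 7 to furyl enone 6. The reverse pairing (a furyl boron reagent onto an anisylidene ketone) is rejected because 2-furylboron reagents protodeboronate readily. The precursor is achiral and the step sets the only stereocentre that needs catalyst control.

**6 ⇒ 4 + 5, and 4 ⇒ 3 ⇒ 2 ⇒ 1.** Claisen–Schmidt condensation of aldehyde 4 with acetophenone 5 forms the C1=C2 bond of the enone. The furan C–O bond comes from copper-catalysed methoxylation of the bromide, run on acetal 2 so that methoxide never meets the free aldehyde; the acetal 3 is hydrolysed during work-up.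

## Roads not taken

**Alternative 1:** Cut C1–aryl and C2–C3. The aryl-rhodium species from 7 adds to the enone terminus C1 of enone–diketone A2, and the rhodium enolate at C2 attacks the C3 carbonyl of the tethered 1,2-diketone, closing ring B to hydroxytetralin A1.
- Merits: one catalytic enantioselective step forms two bonds and ring B; ring A is an ordinary dimethoxyarene, so no acid-labile alkoxyfuran is carried. In step count and sturdiness of intermediates this road is at least the equal of the chosen plan.
- Weak points: the benzylic methylene between ring A and the diketone in A2 enolises readily, which blunts the C3 carbonyl as an acceptor. The diketone is also an electrophile for direct 1,2-arylation. Water must then be lost from C3–OH and C4–H, but the easy E1cB path uses the acidic C2–H and gives the C2=C3 enedione, which erases C2 and needs a later double-bond shift.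
- Comparison: the chosen plan has C3=C4 and the final oxidation level in place before the ring closes, and its stereodefining step is a plain intermolecular 1,4-addition with no competing electrophile.

**Alternative 2:** No new sigma bond is made. Sc(OTf)3 heterolyses the C2–C4 bond shared by the three- and five-membered rings of cyclopropane-fused indane A4, and loss of the C3 proton gives heptamethyl ether A3 with C3=C4 and ring B expanded to six members.
- Merits: the ring expansion lands directly on the correct skeleton and oxidation level, the ring-A oxygen para to C4a stabilises the benzylic cation at C4, and C2 is reprotonated under thermodynamic control.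
- Weak points: the difficulty moves into A4. Its quaternary C2 and three cyclopropane centres must be built on a 1-aryl-indene, whose C1 stereocentre is labile toward hydrogen shifts. Both C2–C4 and C3–C4 are donor–acceptor bonds, and cleaving the exocyclic one gives an indene with no expansion.
- Comparison: its final stage is more direct than the chosen plan's. The chosen plan answers with a ring-forming step whose bond pattern is fixed by tether length and a quaternary bridgehead, and with a C1 centre made where nothing can racemise it.

**Alternative 3:** Cut C1–C2 and C3–C4. The photoenol of 2-benzylbenzaldehyde A6 adds across the C2=C3 bond of trans-diaroylethylene A7 to give hydroxytetralin A5; E1cB loss of the C4 hydroxyl with the acidic C3–H then gives C3=C4 without regiochemical ambiguity.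
- Merits: this is the shortest and most convergent road, with two simple achiral partners, one of them symmetric, and both ring-B bonds made in one step. For racemic material it is clearly better than the chosen plan.
- Weak points: A7 absorbs light and isomerises about its double bond. The photoenol needs an aryl group on the diene terminus, which shortens its lifetime and blurs the geometry that sets C1 relative to C2. Enantiocontrol would rest on a chiral Lewis acid holding a non-chelating diketone during a photochemical step.
- Comparison: the chosen plan is about twice as long and sets against this only a reliable, catalyst-controlled source of absolute configuration at C1.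

Key step: step 9

Remark on the chemistry: C2 is α to a ketone and step 5 is not expected to discriminate its faces, so 10 and 12–16 are each carried with their C2 epimer; names and SMILES show the epimer that maps onto 19 (the C2 descriptor changes from R in 10 to S from 12 on only through the priority rules), and both series converge at 18 in step 9.

## Route

Step 1
Reactants: 1 4-bromofuran-2-carbaldehyde
Product: 2 4-bromo-2-(dimethoxymethyl)furan
Conditions: HC(OMe)3, MeOH, TsOH·H2O (cat.), 23 °C; then Et3N
Reagents that add atoms: trimethyl orthoformate COC(OC)OC; methanol CO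
Why: Acid-catalysed acetalisation with the orthoformate as water scavenger; the acetal keeps the aldehyde away from hot methoxide in step 2.

Step 2
Reactants: 2 4-bromo-2-(dimethoxymethyl)furan
Product: 4 4-methoxyfuran-2-carbaldehyde, via 2-(dimethoxymethyl)-4-methoxyfuran 3 (not isolated)
Conditions: NaOMe (3 equiv), CuBr (10 mol%), MeOH–NMP, 100 °C; extractive work-up; then PPTS (cat.), acetone–H2O, 23 °C
Reagents that add atoms: sodium methoxide [Na+].[O-]C; water O
Why: Ullmann-type copper-catalysed methoxylation of a heteroaryl bromide, the usual entry to 3-alkoxy five-membered heteroarenes; the furfural-type acetal then hydrolyses under buffered acid much faster than the methoxyfuran because its oxocarbenium ion is stabilised by the furan ring.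

Step 3
Reactants: 4 4-methoxyfuran-2-carbaldehyde; 5 1-(2,4-dimethoxyphenyl)ethan-1-one
Product: 6 (E)-1-(2,4-dimethoxyphenyl)-3-(4-methoxyfuran-2-yl)prop-2-en-1-one
Conditions: NaOH, EtOH–H2O, 0 → 23 °C
Reagents that add atoms: none
Why: Claisen–Schmidt condensation of a non-enolisable heteroaryl aldehyde with an aryl methyl ketone; the E-enone is the thermodynamic product and the basic medium suits the acid-labile methoxyfuran.

Step 4
Reactants: 6 (E)-1-(2,4-dimethoxyphenyl)-3-(4-methoxyfuran-2-yl)prop-2-en-1-one; 7 (4-methoxyphenyl)boronic acid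
Product: 8 (3R)-1-(2,4-dimethoxyphenyl)-3-(4-methoxyfuran-2-yl)-3-(4-methoxyphenyl)propan-1-one
Conditions: [Rh(OH)((S)-BINAP)]2 (2.5 mol%), 7 (2 equiv), dioxane–H2O (10:1), 40 °C
Reagents that add atoms: none
Why: Rhodium-catalysed asymmetric 1,4-addition of an arylboronic acid to an acyclic E-enone (Hayashi–Miyaura reaction), run base-free and near room temperature with the hydroxo-rhodium dimer; C1 is set by catalyst control, and on the facial model for E-enones the (S)-ligand should give the (3R)-ketone, the antipodal ligand being the remedy if this heteroaryl enone reverses the sense.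

Step 5
Reactants: 8 (3R)-1-(2,4-dimethoxyphenyl)-3-(4-methoxyfuran-2-yl)-3-(4-methoxyphenyl)propan-1-one; 9 2-bromo-1-(2,4-dimethoxyphenyl)ethan-1-one
Product: 10 (2R)-1,4-bis(2,4-dimethoxyphenyl)-2-[(R)-(4-methoxyfuran-2-yl)(4-methoxyphenyl)methyl]butane-1,4-dione
Conditions: LiHMDS (1.05 equiv), THF, −78 °C; then 9 (1.1 equiv), −78 → −20 °C
Reagents that add atoms: none
Why: SN2 alkylation of a lithium ketone enolate with a phenacyl bromide to form the C2–C3 bond of a 1,4-diketone; the electron-rich aryl ring of 9 lowers its carbonyl electrophilicity and α-acidity, which favours displacement over carbonyl addition and proton transfer; C2 forms without useful control and is corrected in step 9.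

Step 6
Reactants: 10 (2R)-1,4-bis(2,4-dimethoxyphenyl)-2-[(R)-(4-methoxyfuran-2-yl)(4-methoxyphenyl)methyl]butane-1,4-dione; 11 3-(trimethylsilyl)prop-2-ynal
Product: 12 (2S)-1,4-bis(2,4-dimethoxyphenyl)-2-[(R)-(4-methoxyfuran-2-yl)(4-methoxyphenyl)methyl]-3-[1-hydroxy-3-(trimethylsilyl)prop-2-yn-1-yl]butane-1,4-dione (both new centres as mixtures)
Conditions: LiHMDS (1.05 equiv), THF, −78 °C; then 11 (1.3 equiv), −78 °C; AcOH quench at −78 °C
Reagents that add atoms: none
Why: Directed aldol addition; kinetic deprotonation should occur at the C3 methylene, not the hindered C2 methine, and only C3 has the two hydrogens needed to become an alkylidene; the ynal reacts by 1,2-addition at low temperature, and the two new centres are destroyed in step 7.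

Step 7
Reactants: 12 (2S)-1,4-bis(2,4-dimethoxyphenyl)-2-[(R)-(4-methoxyfuran-2-yl)(4-methoxyphenyl)methyl]-3-[1-hydroxy-3-(trimethylsilyl)prop-2-yn-1-yl]butane-1,4-dione
Product: 14 (2S,3E)-1,4-bis(2,4-dimethoxyphenyl)-2-[(R)-(4-methoxyfuran-2-yl)(4-methoxyphenyl)methyl]-3-[3-(trimethylsilyl)prop-2-yn-1-ylidene]butane-1,4-dione, via propargylic mesylate 13 (not isolated)
Conditions: MsCl, Et3N (3 equiv), CH2Cl2, −20 → 23 °C
Reagents that add atoms: none
Why: Mesylation and E1cB elimination through the C3 enolate; the slim alkynyl group should settle trans to the C3 aroyl group, as β-substituents of α-branched enones do, and this E geometry places the alkyne cis to C2 as the tether requires.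

Step 8
Reactants: 14 (2S,3E)-1,4-bis(2,4-dimethoxyphenyl)-2-[(R)-(4-methoxyfuran-2-yl)(4-methoxyphenyl)methyl]-3-[3-(trimethylsilyl)prop-2-yn-1-ylidene]butane-1,4-dione
Product: 15 (2S,3E)-1,4-bis(2,4-dimethoxyphenyl)-2-[(R)-(4-methoxyfuran-2-yl)(4-methoxyphenyl)methyl]-3-(prop-2-yn-1-ylidene)butane-1,4-dione
Conditions: TBAF, AcOH (1:1), THF, 0 °C
Reagents that add atoms: none
Why: Fluoride-induced protodesilylation of an alkynylsilane; the acetic acid buffer keeps the medium from deprotonating C2 (which would open a path to a vinylallene) or adding to the enynone.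

Step 9
Reactants: 15 (2S,3E)-1,4-bis(2,4-dimethoxyphenyl)-2-[(R)-(4-methoxyfuran-2-yl)(4-methoxyphenyl)methyl]-3-(prop-2-yn-1-ylidene)butane-1,4-dione
Product: 18 [(1R,2S)-6-hydroxy-7-methoxy-1-(4-methoxyphenyl)-1,2-dihydronaphthalene-2,3-diyl]bis[(2,4-dimethoxyphenyl)methanone], via oxa-bridged cycloadduct 16 (not isolated), via cis-dihydronaphthalene 17 (not isolated)
Conditions: PhMe (0.01 M), BHT (cat.), 110 °C, Ar; then DBU (0.3 equiv), 40 °C
Reagents that add atoms: none
Why: The 4-methoxyfuran (diene, raised in energy by the alkoxy donor) and the terminal alkyne (dienophile, activated through C3=C4 by the C3 aroyl group) should combine in a thermal intramolecular Diels–Alder reaction of a furan, the known reaction type being furan–alkyne cycloaddition followed by oxanorbornadiene-to-phenol aromatisation. Ring B closes through the four-atom tether C1–C2–C3=C4 by formation of C4a–C8a, a six-membered carbocycle and the only size the tether allows, while the simultaneous C5–C6 bond completes the future ring A in oxanorbornadiene 16, whose oxygen bridges C8a and C6. Because C8a is quaternary, only heterolysis of C8a–O can lead to an arene; the cation is a vinylogous oxocarbenium ion stabilised by the C7 methoxy group through C8=C7, and loss of the C6 proton gives the C6 phenol, so oxygen ends at C6 and C7 and nowhere else. The regiochemistry of the cycloaddition is fixed by the tether and needs the alkyne cis to C2 on C3=C4, which step 7 provides. The two bridgehead centres of 16 are transient, either bridge face converges on the same arene, and C1 is untouched. C2 is set here under thermodynamic control: DBU equilibrates the cis isomer 17 through the extended enolate to trans isomer 18, in which the C1 aryl and C2 aroyl groups are both pseudoaxial and avoid the peri hydrogen at C8 and the C3 aroyl group. High dilution suppresses intermolecular cycloaddition, and the absence of acid preserves the methoxyfuran until it has reacted.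

Step 10
Reactants: 18 [(1R,2S)-6-hydroxy-7-methoxy-1-(4-methoxyphenyl)-1,2-dihydronaphthalene-2,3-diyl]bis[(2,4-dimethoxyphenyl)methanone]
Product: 19 [(1R,2S)-6,7-dihydroxy-1-(4-hydroxyphenyl)-1,2-dihydronaphthalene-2,3-diyl]bis[(2,4-dihydroxyphenyl)methanone]
Conditions: BBr3 (15 equiv), CH2Cl2, −78 → 23 °C, Ar; then MeOH and H2O, 0 °C
Reagents that add atoms: none
Why: Lewis-acid O-demethylation of aryl methyl ethers; the ortho-methoxy groups cleave first with chelation, and the resulting six-membered boron chelates tie up both carbonyl oxygens, which should block furan-forming cyclodehydration of the 1,4-diketone; C1 has no pathway to epimerise and C2 is already in its stable trans configuration.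

## Compound list

1 | 4-bromofuran-2-carbaldehyde | O=Cc1cc(Br)co1 | starting material
2 | 4-bromo-2-(dimethoxymethyl)furan | COC(OC)c1cc(Br)co1 | intermediate
3 | 2-(dimethoxymethyl)-4-methoxyfuran | COC(OC)c1cc(OC)co1 | intermediate
4 | 4-methoxyfuran-2-carbaldehyde | COc1coc(C=O)c1 | intermediate
5 | 1-(2,4-dimethoxyphenyl)ethan-1-one | CC(=O)c1ccc(OC)cc1OC | starting material
6 | (E)-1-(2,4-dimethoxyphenyl)-3-(4-methoxyfuran-2-yl)prop-2-en-1-one | COc1coc(/C=C/C(=O)c2ccc(OC)cc2OC)c1 | intermediate
7 | (4-methoxyphenyl)boronic acid | COc1ccc(B(O)O)cc1 | starting material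
8 | (3R)-1-(2,4-dimethoxyphenyl)-3-(4-methoxyfuran-2-yl)-3-(4-methoxyphenyl)propan-1-one | COc1coc(c1)[C@@H](c1ccc(OC)cc1)CC(=O)c1ccc(OC)cc1OC | intermediate
9 | 2-bromo-1-(2,4-dimethoxyphenyl)ethan-1-one | COc1ccc(C(=O)CBr)c(OC)c1 | starting material
10 | (2R)-1,4-bis(2,4-dimethoxyphenyl)-2-[(R)-(4-methoxyfuran-2-yl)(4-methoxyphenyl)methyl]butane-1,4-dione | COc1coc(c1)[C@@H](c1ccc(OC)cc1)[C@@H](CC(=O)c1ccc(OC)cc1OC)C(=O)c1ccc(OC)cc1OC | intermediate
11 | 3-(trimethylsilyl)prop-2-ynal | O=CC#C[Si](C)(C)C | starting material
12 | (2S)-1,4-bis(2,4-dimethoxyphenyl)-2-[(R)-(4-methoxyfuran-2-yl)(4-methoxyphenyl)methyl]-3-[1-hydroxy-3-(trimethylsilyl)prop-2-yn-1-yl]butane-1,4-dione, mixture at C3 and at the carbinol carbon | COc1coc(c1)[C@@H](c1ccc(OC)cc1)[C@@H](C(C(O)C#C[Si](C)(C)C)C(=O)c1ccc(OC)cc1OC)C(=O)c1ccc(OC)cc1OC | intermediate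
13 | methanesulfonate of 12 at the propargylic hydroxyl | COc1coc(c1)[C@@H](c1ccc(OC)cc1)[C@@H](C(C(OS(C)(=O)=O)C#C[Si](C)(C)C)C(=O)c1ccc(OC)cc1OC)C(=O)c1ccc(OC)cc1OC | intermediate
14 | (2S,3E)-1,4-bis(2,4-dimethoxyphenyl)-2-[(R)-(4-methoxyfuran-2-yl)(4-methoxyphenyl)methyl]-3-[3-(trimethylsilyl)prop-2-yn-1-ylidene]butane-1,4-dione | COc1coc(c1)[C@@H](c1ccc(OC)cc1)[C@@H](/C(=C\C#C[Si](C)(C)C)C(=O)c1ccc(OC)cc1OC)C(=O)c1ccc(OC)cc1OC | intermediate
15 | (2S,3E)-1,4-bis(2,4-dimethoxyphenyl)-2-[(R)-(4-methoxyfuran-2-yl)(4-methoxyphenyl)methyl]-3-(prop-2-yn-1-ylidene)butane-1,4-dione | COc1coc(c1)[C@@H](c1ccc(OC)cc1)[C@@H](/C(=C\C#C)C(=O)c1ccc(OC)cc1OC)C(=O)c1ccc(OC)cc1OC | intermediate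
16 | oxanorbornadiene cycloadduct: 1,2-dihydronaphthalene skeleton with an oxygen bridge from C8a to C6, double bonds C3=C4, C4a=C5 and C7=C8, methoxy at C7, C1 and C2 as in 15, bridge on either face | COC1=CC23OC1C=C2C=C(C(=O)c1ccc(OC)cc1OC)[C@@H](C(=O)c1ccc(OC)cc1OC)[C@@H]3c1ccc(OC)cc1 | intermediate
17 | [(1R,2R)-6-hydroxy-7-methoxy-1-(4-methoxyphenyl)-1,2-dihydronaphthalene-2,3-diyl]bis[(2,4-dimethoxyphenyl)methanone] (cis) | O=C(C1=Cc2cc(O)c(OC)cc2[C@@H](c2ccc(OC)cc2)[C@H]1C(=O)c1ccc(OC)cc1OC)c1ccc(OC)cc1OC | intermediate
18 | [(1R,2S)-6-hydroxy-7-methoxy-1-(4-methoxyphenyl)-1,2-dihydronaphthalene-2,3-diyl]bis[(2,4-dimethoxyphenyl)methanone] (trans) | O=C(C1=Cc2cc(O)c(OC)cc2[C@@H](c2ccc(OC)cc2)[C@@H]1C(=O)c1ccc(OC)cc1OC)c1ccc(OC)cc1OC | intermediate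
19 | [(1R,2S)-6,7-dihydroxy-1-(4-hydroxyphenyl)-1,2-dihydronaphthalene-2,3-diyl]bis[(2,4-dihydroxyphenyl)methanone] | O=C(C1=Cc2cc(O)c(O)cc2[C@@H](c2ccc(O)cc2)[C@@H]1C(=O)c1ccc(O)cc1O)c1ccc(O)cc1O | target

## Step count and least certain steps

Total step count: 10. Longest linear sequence: 10 steps (1 → 19); 5, 7, 9 and 11 are purchased and enter directly.

**Step 9 (key step).** The alkyne is activated only vinylogously, so the cycloaddition may be slower than competing processes at the temperatures the substrate tolerates. These are a thermal hydrogen shift from C2 to the alkyne terminus giving a vinylallene, polymerisation of the enynone, loss of the alkoxyfuran, and isomerisation about C3=C4, which takes the alkyne out of reach. The fallback gives up the furan, takes ring A from an arene and closes ring B by an intramolecular aldol condensation; it sets out from 5 and comes back at 19. Claisen–Schmidt condensation of 5 with purchased 2-bromo-4,5-dimethoxybenzaldehyde would give bromochalcone F1. The rhodium-catalysed arylation of step 4 with 7 would give (3R)-ketone F2, the aryl bromide being inert to the catalyst. Alkylation with 9 as in step 5 would give diketone F3. Palladium-catalysed formylation of the aryl bromide (Pd(OAc)2, di(1-adamantyl)-n-butylphosphine, CO/H2, TMEDA, toluene, 100 °C) would give aldehyde F4. Piperidinium acetate in warm toluene would then condense the C3 methylene with the aldehyde, the only closure that can dehydrate, to give heptamethyl ether F5 with C2 equilibrated to trans. BBr3 as in step 10 would convert F5 to 19.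

**Step 6.** Deprotonation may occur at C2 instead of C3, the enolate may exchange protons with the adduct, the aldolate may revert on warming, or the base may add to the ynal; the elimination of step 7 may also give the wrong alkene geometry. The fallback builds the enyne by cross-coupling; it sets out from 10 and comes back at 14. Claisen formylation (NaH, ethyl formate, THF) can only stop at C3, because only there is the product a stabilised enolate, and would give hydroxymethylidene diketone F6. Triflation under non-chelating conditions (Tf2O, DBU, CH2Cl2, −78 °C) is meant to place the triflate trans to the C3 aroyl group in enol triflate F7. Sonogashira coupling with ethynyltrimethylsilane (PdCl2(PPh3)2, CuI, i-Pr2NH, THF, 23 °C) would then give 14.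

**Step 5.** The enolate may take a proton from the α-bromo ketone, add to its carbonyl with epoxide closure, or be alkylated twice. The fallback makes the same 1,4-diketone by acyl-anion addition; it sets out from 8 and comes back at 10. The lithium enolate of 8 with dimethylmethylideneammonium iodide would give Mannich base F8. Quaternisation with MeI and elimination with NaHCO3 would give α-methylene ketone F9. A Stetter reaction of F9 with 2,4-dimethoxybenzaldehyde (3-benzyl-5-(2-hydroxyethyl)-4-methylthiazolium chloride, Et3N, dioxane, 70 °C) would add the acyl anion equivalent to the methylene terminus and give 10.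

**Step 2.** The copper-mediated substitution may stall on the electron-rich furan position or end in reduction of the C–Br bond, and the new enol ether may hydrolyse while the aldehyde is unmasked. The fallback reverses the polarity of the C–O coupling; it sets out from 2 and comes back at 3. Miyaura borylation (B2pin2, Pd(dppf)Cl2, KOAc, dioxane, 80 °C) would give boronate F10. Chan–Lam coupling with methanol (Cu(OAc)2, DMAP, MeOH, O2, 23 °C) would give 3, which is hydrolysed to 4 as in step 2.

## Further compounds

F1 | step 9 | (E)-3-(2-bromo-4,5-dimethoxyphenyl)-1-(2,4-dimethoxyphenyl)prop-2-en-1-one | COc1ccc(C(=O)/C=C/c2cc(OC)c(OC)cc2Br)c(OC)c1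
F2 | step 9 | (3R)-3-(2-bromo-4,5-dimethoxyphenyl)-1-(2,4-dimethoxyphenyl)-3-(4-methoxyphenyl)propan-1-one | COc1cc(Br)c(cc1OC)[C@@H](c1ccc(OC)cc1)CC(=O)c1ccc(OC)cc1OC
F3 | step 9 | (2R)-2-[(R)-(2-bromo-4,5-dimethoxyphenyl)(4-methoxyphenyl)methyl]-1,4-bis(2,4-dimethoxyphenyl)butane-1,4-dione, with its C2 epimer | COc1cc(Br)c(cc1OC)[C@@H](c1ccc(OC)cc1)[C@@H](CC(=O)c1ccc(OC)cc1OC)C(=O)c1ccc(OC)cc1OC
F4 | step 9 | 2-[(1R,2R)-2-(2,4-dimethoxybenzoyl)-4-(2,4-dimethoxyphenyl)-1-(4-methoxyphenyl)-4-oxobutyl]-4,5-dimethoxybenzaldehyde, with its C2 epimer | COc1cc(C=O)c(cc1OC)[C@@H](c1ccc(OC)cc1)[C@@H](CC(=O)c1ccc(OC)cc1OC)C(=O)c1ccc(OC)cc1OC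
F5 | step 9 | [(1R,2S)-6,7-dimethoxy-1-(4-methoxyphenyl)-1,2-dihydronaphthalene-2,3-diyl]bis[(2,4-dimethoxyphenyl)methanone] | O=C(C1=Cc2cc(OC)c(OC)cc2[C@@H](c2ccc(OC)cc2)[C@@H]1C(=O)c1ccc(OC)cc1OC)c1ccc(OC)cc1OC
F6 | step 6 | (2S)-1,4-bis(2,4-dimethoxyphenyl)-3-(hydroxymethylidene)-2-[(R)-(4-methoxyfuran-2-yl)(4-methoxyphenyl)methyl]butane-1,4-dione, with its C2 epimer, enol geometry not fixed | COc1coc(c1)[C@@H](c1ccc(OC)cc1)[C@@H](C(=CO)C(=O)c1ccc(OC)cc1OC)C(=O)c1ccc(OC)cc1OC
F7 | step 6 | (2S,3E)-1,4-bis(2,4-dimethoxyphenyl)-2-[(R)-(4-methoxyfuran-2-yl)(4-methoxyphenyl)methyl]-3-{[(trifluoromethanesulfonyl)oxy]methylidene}butane-1,4-dione, with its C2 epimer | COc1coc(c1)[C@@H](c1ccc(OC)cc1)[C@@H](/C(=C\OS(=O)(=O)C(F)(F)F)C(=O)c1ccc(OC)cc1OC)C(=O)c1ccc(OC)cc1OC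
F8 | step 5 | (3R)-2-[(dimethylamino)methyl]-1-(2,4-dimethoxyphenyl)-3-(4-methoxyfuran-2-yl)-3-(4-methoxyphenyl)propan-1-one, mixture at C2 | COc1coc(c1)[C@@H](c1ccc(OC)cc1)C(CN(C)C)C(=O)c1ccc(OC)cc1OC
F9 | step 5 | 1-(2,4-dimethoxyphenyl)-2-[(S)-(4-methoxyfuran-2-yl)(4-methoxyphenyl)methyl]prop-2-en-1-one (same spatial arrangement as 8; descriptor changed by the priority rules) | COc1coc(c1)[C@@H](c1ccc(OC)cc1)C(=C)C(=O)c1ccc(OC)cc1OC
F10 | step 2 | 2-[5-(dimethoxymethyl)furan-3-yl]-4,4,5,5-tetramethyl-1,3,2-dioxaborolane | COC(OC)c1cc(B2OC(C)(C)C(C)(C)O2)co1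
A1 | alternative 1 | [(1R,2S,3R)-3-hydroxy-6,7-dimethoxy-1-(4-methoxyphenyl)-1,2,3,4-tetrahydronaphthalene-2,3-diyl]bis[(2,4-dimethoxyphenyl)methanone] | O=C(c1ccc(OC)cc1OC)[C@@]1(O)Cc2cc(OC)c(OC)cc2[C@@H](c2ccc(OC)cc2)[C@@H]1C(=O)c1ccc(OC)cc1OC
A2 | alternative 1 | 1-(2,4-dimethoxyphenyl)-3-{2-[(E)-3-(2,4-dimethoxyphenyl)-3-oxoprop-1-en-1-yl]-4,5-dimethoxyphenyl}propane-1,2-dione | COc1cc(CC(=O)C(=O)c2ccc(OC)cc2OC)c(/C=C/C(=O)c2ccc(OC)cc2OC)cc1OC
A3 | alternative 2 | [(1R,2S)-6,7-dimethoxy-1-(4-methoxyphenyl)-1,2-dihydronaphthalene-2,3-diyl]bis[(2,4-dimethoxyphenyl)methanone] | O=C(C1=Cc2cc(OC)c(OC)cc2[C@@H](c2ccc(OC)cc2)[C@@H]1C(=O)c1ccc(OC)cc1OC)c1ccc(OC)cc1OC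
A4 | alternative 2 | 1,6a-bis(2,4-dimethoxybenzoyl)-3,4-dimethoxy-6-(4-methoxyphenyl)-1,1a,6,6a-tetrahydrocyclopropa[a]indene, aryl-bearing carbon configured as in the target, cyclopropane centres not assigned | O=C(c1ccc(OC)cc1OC)C1C2c3cc(OC)c(OC)cc3[C@@H](c3ccc(OC)cc3)C12C(=O)c1ccc(OC)cc1OC
A5 | alternative 3 | [(1R,2S,3R,4R)-4-hydroxy-6,7-dimethoxy-1-(4-methoxyphenyl)-1,2,3,4-tetrahydronaphthalene-2,3-diyl]bis[(2,4-dimethoxyphenyl)methanone] | O=C(c1ccc(OC)cc1OC)[C@H]1[C@@H](O)c2cc(OC)c(OC)cc2[C@@H](c2ccc(OC)cc2)[C@@H]1C(=O)c1ccc(OC)cc1OC
A6 | alternative 3 | 4,5-dimethoxy-2-(4-methoxybenzyl)benzaldehyde | COc1ccc(Cc2cc(OC)c(OC)cc2C=O)cc1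
A7 | alternative 3 | (E)-1,4-bis(2,4-dimethoxyphenyl)but-2-ene-1,4-dione | COc1ccc(C(=O)/C=C/C(=O)c2ccc(OC)cc2OC)c(OC)c1
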